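**Strategy.** The dienone ring is numbered C1 (ring ketone), C2 (acyl), C3 (enol), C4 (cyclopentylmethyl), C5 (enol), C6 (quaternary). Its 1,3,5-oxygenation is exploited: a siloxypropyne supplies C5–C6 and is inserted into the C1–C4 bond of a 2-alkyl-3-siloxycyclobutenone that already carries the limonene-derived cyclopentane. In one thermal operation (Danheiser benzannulation: ring opening to a vinylketene, [2+2], second opening, 6π closure) C1–C6 and C4–C5 are formed and the temporary C1–C4 bond is cleaved, giving a regiodefined phloroglucinol. Acyl transfer to C2 and a catalyst-controlled dearomative prenylation at C6 complete the target.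

Key step: step 7

Assumption: the sense of induction of the chiral diphosphine in step 11 cannot be fixed by analogy, so the enantiomer of the ligand that gives the R configuration at C6 in a test run is used.

Step 1
Reactants: 1 (4R)-limonene 1,2-oxide (commercial cis/trans mixture)
Product: 2 (3R)-6-oxo-3-(prop-1-en-2-yl)heptanal
Conditions: H5IO6, THF/H2O, 0 °C to rt
Reagents that add atoms: water, O
Why: Periodic acid hydrolyses the epoxide and cleaves the resulting 1,2-diol (oxidative glycol cleavage), so both epoxide diastereomers should converge on one keto aldehyde while the isopropenyl group and the (R)-centre from limonene stay untouched.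

Step 2
Reactants: 2 (3R)-6-oxo-3-(prop-1-en-2-yl)heptanal
Product: 3 (1S,2R,5R)-2-hydroxy-2-methyl-5-(prop-1-en-2-yl)cyclopentane-1-carbaldehyde
Conditions: L-proline (20 mol%), CH2Cl2, 0 °C to rt
Reagents that add atoms: none
Why: Proline-catalysed 5-enolexo intramolecular aldol reaction in which the aldehyde enamine adds to the methyl ketone through the carboxylic-acid-hydrogen-bonded transition state, L-proline being matched with the existing (R)-centre, so that the formyl group should end trans to isopropenyl (ring C1 set as S) and cis to the new tertiary hydroxyl (ring C2 set as R), which is also the least strained isomer.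

Step 3
Reactants: 3 (1S,2R,5R)-2-hydroxy-2-methyl-5-(prop-1-en-2-yl)cyclopentane-1-carbaldehyde
Product: 4 (1S,2R,5R)-2-methyl-5-(prop-1-en-2-yl)-2-(triethylsilyloxy)cyclopentane-1-carbaldehyde
Conditions: Et3SiOTf, 2,6-lutidine, CH2Cl2, −78 °C
Reagents that add atoms: triethylsilyl trifluoromethanesulfonate, CC[Si](CC)(CC)OS(=O)(=O)C(F)(F)F
Why: Silylation of the tertiary alcohol with a silyl triflate and a hindered base should block retro-aldol cleavage and later ketene trapping without touching the aldehyde or its α-centre at low temperature.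

Step 4
Reactants: 4 (1S,2R,5R)-2-methyl-5-(prop-1-en-2-yl)-2-(triethylsilyloxy)cyclopentane-1-carbaldehyde; 5 cyclobutane-1,3-dione
Product: 7 3-hydroxy-2-{[(1S,2R,5R)-2-methyl-5-(prop-1-en-2-yl)-2-(triethylsilyloxy)cyclopentyl]methyl}cyclobut-2-en-1-one, via alkylidene dione 6 (not isolated)
Conditions: Hantzsch ester (diethyl 2,6-dimethyl-1,4-dihydropyridine-3,5-dicarboxylate), L-proline (5 mol%), CH2Cl2, rt
Reagents that add atoms: none
Why: Three-component reductive alkylation of a cyclic 1,3-dione (Knoevenagel condensation with the aldehyde, then conjugate hydride transfer from the dihydropyridine to alkylidene 6) should alkylate the carbon between the two carbonyls, no stereocentre being formed and the trans,trans arrangement at the former formyl-bearing carbon being the thermodynamic one should it equilibrate.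

Step 5
Reactants: 7 3-hydroxy-2-(cyclopentylmethyl)cyclobut-2-en-1-one
Product: 8 2-{[(1S,2R,5R)-2-methyl-5-(prop-1-en-2-yl)-2-(triethylsilyloxy)cyclopentyl]methyl}-3-(triisopropylsilyloxy)cyclobut-2-en-1-one
Conditions: i-Pr3SiOTf, Et3N, CH2Cl2, −78 to 0 °C
Reagents that add atoms: triisopropylsilyl trifluoromethanesulfonate, CC(C)[Si](C(C)C)(C(C)C)OS(=O)(=O)C(F)(F)F
Why: O-Silylation of the vinylogous acid, whose two enol forms are identical, should give the vinylogous silyl ester, that is the 3-siloxycyclobutenone needed as vinylketene precursor.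

Step 6
Reactants: 9 1-propynyllithium
Product: 11 triisopropyl(prop-1-yn-1-yloxy)silane, via lithium ynolate 10 (not isolated)
Conditions: t-BuOOH, LiN(SiMe3)2, THF, −78 °C; then 9, −78 to 0 °C; then i-Pr3SiOTf, −78 °C
Reagents that add atoms: tert-butyl hydroperoxide, CC(C)(C)OO; triisopropylsilyl trifluoromethanesulfonate, CC(C)[Si](C(C)C)(C(C)C)OS(=O)(=O)C(F)(F)F
Why: Electrophilic oxygenation of the lithium acetylide by lithium tert-butyl peroxide should give the lithium ynolate, whose O-silylation with the bulky silyl triflate gives the siloxyalkyne.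

Step 7
Reactants: 8 2-(cyclopentylmethyl)-3-(triisopropylsilyloxy)cyclobut-2-en-1-one; 11 triisopropyl(prop-1-yn-1-yloxy)silane
Product: 15 2-methyl-4-{[(1S,2R,5R)-2-methyl-5-(prop-1-en-2-yl)-2-(triethylsilyloxy)cyclopentyl]methyl}-3,5-bis(triisopropylsilyloxy)phenol, via vinylketene 12 (not isolated), via vinylcyclobutenone 13 (not isolated), via dienylketene 14 (not isolated)
Conditions: 11 (2.5 equiv), toluene, 110 °C, sealed tube, argon
Reagents that add atoms: none
Why: Danheiser benzannulation: thermal 4π electrocyclic opening of cyclobutenone 8 gives vinylketene 12, whose ketene C=C bond adds the electron-rich siloxyalkyne in a [2+2] cycloaddition, the methyl-bearing alkyne carbon attacking the ketene carbonyl carbon (C1–C6) and the siloxy-bearing carbon joining the ketene α-carbon (C4–C5), to give 13. A second 4π opening cleaves the old C1–C4 bond to dienylketene 14, and the six-membered ring is closed by thermal 6π disrotatory electrocyclisation (C1–C2) followed by tautomerisation to the phenol. The closest known reaction type is the benzannulation of 3-alkoxy- or 3-siloxycyclobutenones with siloxyalkynes to resorcinol and phloroglucinol silyl ethers; the four-membered ring of 13 is closed by [2+2] cycloaddition and the benzene ring by electrocyclisation. No stereocentre is created, since the quaternary centre of 13 is lost on ring opening and the three cyclopentane centres are remote from all reacting atoms. The step needs regioselectivity, which the polarisation of the ynol ether secures, and chemoselectivity of the ketene for the alkyne over the isopropenyl group, which is secured by the excess of the far more nucleophilic alkyne and by the trans relation of side chain and isopropenyl on the cyclopentane (an intramolecular [2+2] would need a trans-fused bicyclo[3.3.0]octane). The tertiary hydroxyl is silylated so that it cannot lactonise onto the ketene.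

Step 8
Reactants: 15 2-methyl-4-(cyclopentylmethyl)-3,5-bis(triisopropylsilyloxy)phenol; 16 (S)-2-methylbutanoic acid
Product: 17 aryl (2S)-2-methylbutanoate of phenol 15
Conditions: DCC, DMAP (cat.), CH2Cl2, 0 °C to rt
Reagents that add atoms: none
Why: Steglich esterification of the only free phenol under neutral carbodiimide conditions should attach the (S)-2-methylbutanoyl group, whose stereocentre comes from the commercial acid, without exposing it to ketene formation or strong base.

Step 9
Reactants: 17 aryl (2S)-2-methylbutanoate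
Product: 18 (2S)-1-(2-hydroxy-3-methyl-5-{[(1S,2R,5R)-2-methyl-5-(prop-1-en-2-yl)-2-(triethylsilyloxy)cyclopentyl]methyl}-4,6-bis(triisopropylsilyloxy)phenyl)-2-methylbutan-1-one
Conditions: hν (254 nm), degassed cyclohexane, rt
Reagents that add atoms: none
Why: Photo-Fries rearrangement, in which homolysis of the aryl ester C–O bond and in-cage recombination of the acyl radical at C2 (the only unsubstituted ring position, the other ortho and the para positions being blocked) should give the chelated ortho-hydroxyaryl ketone under neutral conditions that spare the silyl ethers, the isopropenyl group and the α-stereocentre.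

Step 10
Reactants: 18 bis(triisopropylsilyl) triethylsilyl acylphenol
Product: 19 (2S)-1-(2,4,6-trihydroxy-3-{[(1S,2R,5R)-2-hydroxy-2-methyl-5-(prop-1-en-2-yl)cyclopentyl]methyl}-5-methylphenyl)-2-methylbutan-1-one
Conditions: Bu4NF, AcOH, THF, 0 °C to rt
Reagents that add atoms: none
Why: Fluoride should cleave the two aryl triisopropylsilyl ethers and the tertiary triethylsilyl ether by Si–F bond formation, while the acetic acid buffer keeps the liberated acylphloroglucinol from base-induced epimerisation and air oxidation.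

Step 11
Reactants: 19 free acylphloroglucinol; 20 3-methylbut-2-en-1-yl acetate (prenyl acetate)
Product: 21 (6R)-3,5-dihydroxy-4-{[(1S,2R,5R)-2-hydroxy-2-methyl-5-(prop-1-en-2-yl)cyclopentyl]methyl}-6-methyl-2-[(2S)-2-methylbutanoyl]-6-(3-methylbut-2-en-1-yl)cyclohexa-2,4-dien-1-one (target)
Conditions: Pd2(dba)3·CHCl3 (2.5 mol%), trans-N,N'-bis(2-diphenylphosphinobenzoyl)-1,2-diaminocyclohexane (7.5 mol%, enantiomer chosen for 21), Et3N, degassed CH2Cl2, 0 °C to rt
Reagents that add atoms: none
Why: Palladium-catalysed asymmetric allylic alkylation of the phloroglucinol anion (Tsuji–Trost-type dearomative C-prenylation) should join the less hindered terminus of the dimethylallyl palladium cation to C6, the methyl-bearing ring carbon that is less shielded than C4, and the chiral pocket of the diphosphine, which distinguishes the chelated acyl flank from the alkyl flank of the planar nucleophile, should set the C6 configuration by catalyst control, the remote cyclopentane and sec-butyl centres having no influence.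

**Compound list**

1 | (4R)-limonene 1,2-oxide, (4R)-1-methyl-4-(prop-1-en-2-yl)-7-oxabicyclo[4.1.0]heptane, cis/trans mixture | CC(=C)[C@@H]1CCC2(C)OC2C1 | starting material
2 | (3R)-6-oxo-3-(prop-1-en-2-yl)heptanal | O=CC[C@@H](CCC(C)=O)C(C)=C | intermediate
3 | (1S,2R,5R)-2-hydroxy-2-methyl-5-(prop-1-en-2-yl)cyclopentane-1-carbaldehyde | C=C(C)[C@@H]1CC[C@@](C)(O)[C@H]1C=O | intermediate
4 | (1S,2R,5R)-2-methyl-5-(prop-1-en-2-yl)-2-(triethylsilyloxy)cyclopentane-1-carbaldehyde | C=C(C)[C@@H]1CC[C@@](C)(O[Si](CC)(CC)CC)[C@H]1C=O | intermediate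
5 | cyclobutane-1,3-dione | O=C1CC(=O)C1 | starting material
6 | 2-alkylidenecyclobutane-1,3-dione from 4 and 5 (cyclopentane configuration as in 4), not isolated | C=C(C)[C@@H]1CC[C@@](C)(O[Si](CC)(CC)CC)[C@H]1C=C1C(=O)CC1=O | intermediate
7 | 3-hydroxy-2-{[(1S,2R,5R)-2-methyl-5-(prop-1-en-2-yl)-2-(triethylsilyloxy)cyclopentyl]methyl}cyclobut-2-en-1-one | C=C(C)[C@@H]1CC[C@@](C)(O[Si](CC)(CC)CC)[C@H]1CC1=C(O)CC1=O | intermediate
8 | 2-{[(1S,2R,5R)-2-methyl-5-(prop-1-en-2-yl)-2-(triethylsilyloxy)cyclopentyl]methyl}-3-(triisopropylsilyloxy)cyclobut-2-en-1-one | C=C(C)[C@@H]1CC[C@@](C)(O[Si](CC)(CC)CC)[C@H]1CC1=C(O[Si](C(C)C)(C(C)C)C(C)C)CC1=O | intermediate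
9 | 1-propynyllithium | CC#C[Li] | starting material
10 | lithium prop-1-yn-1-olate, not isolated | CC#CO[Li] | intermediate
11 | triisopropyl(prop-1-yn-1-yloxy)silane | CC#CO[Si](C(C)C)(C(C)C)C(C)C | intermediate
12 | vinylketene, 2-(cyclopentylmethyl)-3-(triisopropylsilyloxy)buta-1,3-dien-1-one, not isolated | C=C(C)[C@@H]1CC[C@@](C)(O[Si](CC)(CC)CC)[C@H]1CC(=C=O)C(=C)O[Si](C(C)C)(C(C)C)C(C)C | intermediate
13 | 4-(cyclopentylmethyl)-2-methyl-3-(triisopropylsilyloxy)-4-[1-(triisopropylsilyloxy)vinyl]cyclobut-2-en-1-one, mixture at the ring quaternary carbon, not isolated | C=C(C)[C@@H]1CC[C@@](C)(O[Si](CC)(CC)CC)[C@H]1CC1(C(=C)O[Si](C(C)C)(C(C)C)C(C)C)C(=O)C(C)=C1O[Si](C(C)C)(C(C)C)C(C)C | intermediate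
14 | dienylketene, 4-(cyclopentylmethyl)-2-methyl-3,5-bis(triisopropylsilyloxy)hexa-1,3,5-trien-1-one, not isolated | C=C(C)[C@@H]1CC[C@@](C)(O[Si](CC)(CC)CC)[C@H]1CC(C(=C)O[Si](C(C)C)(C(C)C)C(C)C)=C(O[Si](C(C)C)(C(C)C)C(C)C)C(C)=C=O | intermediate
15 | 2-methyl-4-{[(1S,2R,5R)-2-methyl-5-(prop-1-en-2-yl)-2-(triethylsilyloxy)cyclopentyl]methyl}-3,5-bis(triisopropylsilyloxy)phenol | C=C(C)[C@@H]1CC[C@@](C)(O[Si](CC)(CC)CC)[C@H]1Cc1c(O[Si](C(C)C)(C(C)C)C(C)C)cc(O)c(C)c1O[Si](C(C)C)(C(C)C)C(C)C | intermediate
16 | (S)-2-methylbutanoic acid | O=C(O)[C@@H](C)CC | starting material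
17 | 2-methyl-4-{[(1S,2R,5R)-2-methyl-5-(prop-1-en-2-yl)-2-(triethylsilyloxy)cyclopentyl]methyl}-3,5-bis(triisopropylsilyloxy)phenyl (2S)-2-methylbutanoate | C=C(C)[C@@H]1CC[C@@](C)(O[Si](CC)(CC)CC)[C@H]1Cc1c(O[Si](C(C)C)(C(C)C)C(C)C)cc(OC(=O)[C@@H](C)CC)c(C)c1O[Si](C(C)C)(C(C)C)C(C)C | intermediate
18 | (2S)-1-(2-hydroxy-3-methyl-5-{[(1S,2R,5R)-2-methyl-5-(prop-1-en-2-yl)-2-(triethylsilyloxy)cyclopentyl]methyl}-4,6-bis(triisopropylsilyloxy)phenyl)-2-methylbutan-1-one | C=C(C)[C@@H]1CC[C@@](C)(O[Si](CC)(CC)CC)[C@H]1Cc1c(O[Si](C(C)C)(C(C)C)C(C)C)c(C(=O)[C@@H](C)CC)c(O)c(C)c1O[Si](C(C)C)(C(C)C)C(C)C | intermediate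
19 | (2S)-1-(2,4,6-trihydroxy-3-{[(1S,2R,5R)-2-hydroxy-2-methyl-5-(prop-1-en-2-yl)cyclopentyl]methyl}-5-methylphenyl)-2-methylbutan-1-one | C=C(C)[C@@H]1CC[C@@](C)(O)[C@H]1Cc1c(O)c(C(=O)[C@@H](C)CC)c(O)c(C)c1O | intermediate
20 | 3-methylbut-2-en-1-yl acetate (prenyl acetate) | CC(=O)OCC=C(C)C | starting material
21 | (6R)-3,5-dihydroxy-4-{[(1S,2R,5R)-2-hydroxy-2-methyl-5-(prop-1-en-2-yl)cyclopentyl]methyl}-6-methyl-2-[(2S)-2-methylbutanoyl]-6-(3-methylbut-2-en-1-yl)cyclohexa-2,4-dien-1-one | C=C(C)[C@@H]1CC[C@@](C)(O)[C@H]1CC1=C(O)[C@@](C)(CC=C(C)C)C(=O)C(C(=O)[C@@H](C)CC)=C1O | target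

**Step count.** Total: 11 steps. Longest linear sequence: 10 steps (steps 1–5 and 7–11); step 6 is a one-step side branch.

**Steps most likely to fail**

Step 11. The chiral palladium catalyst may discriminate poorly between the two faces of C6, because the two flanks of the planar nucleophile differ only one atom further out. The bulky dimethylallyl electrophile may also leak to the branched isomer, to O-alkylation or to attack at C4. Fallback: setting out from 19, the same palladium/diphosphine system (ligand enantiomer chosen for the 6R product) is used with allyl methyl carbonate, the electrophile for which asymmetric allylic dearomatisation is best established, to give the C6-allyl dienone F1. Cross-metathesis of F1 with 2-methylbut-2-ene (second-generation Grubbs catalyst, RuCl2(H2IMes)(PCy3)(=CHPh), CH2Cl2, 40 °C) should then convert allyl into prenyl and come back to the route at 21; the 1,1-disubstituted isopropenyl group should not take part.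

Step 4. Elimination of the β-silyloxy group through the enamine or through alkylidene 6, or opening of the strained dione by the amine catalyst, may outrun condensation with the hindered α-branched aldehyde. Fallback (sp3–sp2 cross-coupling instead of condensation): setting out from 4, reduction with NaBH4 in MeOH gives the primary alcohol F2, and I2/PPh3/imidazole converts it into the primary iodide F3. Zinc insertion (Zn dust, LiCl, THF) gives the alkylzinc iodide F4. In parallel, 5 is O-silylated (i-Pr3SiOTf, Et3N) to 3-(triisopropylsilyloxy)cyclobut-2-en-1-one F5 and brominated with NBS to 2-bromo-3-(triisopropylsilyloxy)cyclobut-2-en-1-one F6. Negishi coupling of F4 with F6 (Pd(OAc)2, 2-dicyclohexylphosphino-2',6'-dimethoxybiphenyl, THF, rt) comes back to the route at 8.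

Step 9. The acyl/aryloxy radical pair may escape the solvent cage, returning phenol 15 and losing the acyl group by decarbonylation, instead of recombining at C2. Fallback (ionic instead of photochemical acyl transfer): setting out from 15, bromination with NBS (CH2Cl2, −78 °C) at the only free ring position gives the bromophenol F7. Steglich esterification with 16 gives the bromoaryl ester F8. Treatment with t-BuLi (2 equiv, THF, −100 °C) should cause bromine–lithium exchange and intramolecular 1,3 O-to-C acyl shift (anionic Fries-type rearrangement) and comes back to the route at 18.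

Further compounds
F1 | step 11 | C6-allyl analogue of 21, (6R)-6-allyl-3,5-dihydroxy-4-(cyclopentylmethyl)-6-methyl-2-[(2S)-2-methylbutanoyl]cyclohexa-2,4-dien-1-one, side chains as in 21 | C=C(C)[C@@H]1CC[C@@](C)(O)[C@H]1CC1=C(O)[C@@](C)(CC=C)C(=O)C(C(=O)[C@@H](C)CC)=C1O
F2 | step 4 | primary alcohol from reduction of 4, [2-methyl-5-(prop-1-en-2-yl)-2-(triethylsilyloxy)cyclopentyl]methanol, configuration as in 4 | C=C(C)[C@@H]1CC[C@@](C)(O[Si](CC)(CC)CC)[C@H]1CO
F3 | step 4 | primary iodide from F2, configuration as in 4 | C=C(C)[C@@H]1CC[C@@](C)(O[Si](CC)(CC)CC)[C@H]1CI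
F4 | step 4 | alkylzinc iodide from F3, configuration as in 4 | C=C(C)[C@@H]1CC[C@@](C)(O[Si](CC)(CC)CC)[C@H]1C[Zn]I
F5 | step 4 | 3-(triisopropylsilyloxy)cyclobut-2-en-1-one | O=C1CC(O[Si](C(C)C)(C(C)C)C(C)C)=C1
F6 | step 4 | 2-bromo-3-(triisopropylsilyloxy)cyclobut-2-en-1-one | O=C1CC(O[Si](C(C)C)(C(C)C)C(C)C)=C1Br
F7 | step 9 | 6-bromo derivative of phenol 15 (bromine ortho to the free hydroxyl) | C=C(C)[C@@H]1CC[C@@](C)(O[Si](CC)(CC)CC)[C@H]1Cc1c(O[Si](C(C)C)(C(C)C)C(C)C)c(Br)c(O)c(C)c1O[Si](C(C)C)(C(C)C)C(C)C
F8 | step 9 | (2S)-2-methylbutanoate ester of bromophenol F7 | C=C(C)[C@@H]1CC[C@@](C)(O[Si](CC)(CC)CC)[C@H]1Cc1c(O[Si](C(C)C)(C(C)C)C(C)C)c(Br)c(OC(=O)[C@@H](C)CC)c(C)c1O[Si](C(C)C)(C(C)C)C(C)C
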